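**Numbering.** Atom labels (C1–C28, O3, O8, O10, O13 and so on) give the position of each atom among the non-hydrogen atoms of the target SMILES. Compound numbers: 1 muconic acid, 2 dimethyl muconate, 3 dienediol, 4 diethyl chlorophosphate, 5 dienyl bis-phosphate, 6 3-bromo-4-methoxyphenol, 7 aryl bromide, 8 aryl Grignard reagent, 9 mono-arylated phosphate, 10 diaryl diene, 11 diketone, 12 diol, 13 1,1,2,2-tetramethoxyethane, 14 mono-closed isochroman, 15 bridged acetal, 16 cage bis(benzyl ether), 17 cage bis-phenol, 18 cage bis(quinone monoketal), 19 cage bis(epoxy enone ketal), 20 cage bis(epoxy alcohol ketal), 21 epoxytwinol A.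

## Analysis of the target

Epoxytwinol A (21) is a twofold-symmetric cage: each half holds an epoxycyclohexenone (ring A: C5, C6, C7, C9, C11, C12 with oxirane O10; ring B: C16, C17, C18, C20, C22, C23 with oxirane O21) fused through its tetrasubstituted alkene (C5=C6, C16=C17) to a dihydropyran (O3, C2, C14, C6, C5, C4 and O26, C27, C15, C16, C17, C25). The two pyrans are tied together by the C4–C25 and C14–C15 bonds, so that C4, C5, C6, C14, C15, C16, C17 and C25 form a cycloocta-1,5-diene and each pyran is a boat with both inter-half bonds on one face. There are twelve stereocentres, six per half (2R, 4S, 9R, 11R, 12S, 14S and, by symmetry, 27R, 25S, 22R, 20R, 18S, 15S), and the twofold axis runs through the midpoints of C4–C25 and C14–C15. The C2 methyl is trans to both inter-half bonds, C4/C25 are forced by the cage once C14/C15 are fixed, each oxirane lies on the face of its carbocycle that carries its own ring oxygen (O3 for ring A; called the α face below), and each hydroxyl (O13, O19) lies on the opposite β face, trans to the oxirane. The sensitive groups are the epoxy ketone and epoxy allylic alcohol (opened by acid, rearranged by base), the enone, and the doubly allylic ether carbons C4/C25. Three things make the synthesis hard: building the strained cage with its six carbon stereocentres in one enantiomeric series; telling the two ring oxygens apart (C7 must end as a ketone and C12 as a carbinol although their surroundings are almost identical); and placing the oxirane on the α face of an alkene that is remote from every stereocentre. The plan rests on C14 and C15: they are adjacent CH centres of like (S,S) configuration, each bonded to one ring carbon (C6, C16) and to a two-carbon arm (C2–C1, C27–C28), which with the rings as arenes and the arms as vinyl groups is a twofold-symmetric 3,4-diarylhexa-1,5-diene that two SN2′ arylations of a six-carbon dienyl dielectrophile can set up in one operation.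

## Retrosynthetic reasoning

**21 from 20.** The last bonds to change are at C7 and C23. These ketones are carried as dimethyl ketals in 20 and freed by mild acid hydrolysis. While C12/C18 are reduced, C7/C23 are therefore not carbonyl groups at all, which removes the regiochemical problem.

**20 from 19.** The C12–H and C18–H bonds are cut. The forward reaction must deliver hydride to the α face, the face that already carries the oxirane, so that O13 and O19 end up β and trans to it. Only one ketone per ring is present in 19, so no choice of carbonyl is needed.

**19 from 18.** The four oxirane C–O bonds (C9–O10, C11–O10, C20–O21, C22–O21) are cut. In 18 each ring has one disubstituted enone alkene (C9=C11, C20=C22) and one tetrasubstituted one, so a nucleophilic epoxidation is regioselective by substitution. The α and β faces of the remote alkene differ only slightly (the C2 methyl lies far off on α, the C27–H of the other half on β), so the forward step needs a chiral reagent and cannot rely on the substrate.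

**18 from 17 from 16.** The dienone ketal rings are traced back to arenes. Oxidative dearomatisation of the bis(4-methoxyphenol) 17 puts the carbonyl on the carbon that bore the free hydroxyl (C12, C18) and the ketal on the carbon that bore the methyl ether (C7, C23); 17 comes from the bis(benzyl ether) 16 by hydrogenolysis. This is why the two oxygens of each arene are differentiated from the start: in a symmetrical dialkoxyarene, or in the quinone derived from it, the C4–O3 bond is turned away from C12=O and offers no handle, so nothing would distinguish C12 from C7.

**16 from 12 and 13.** The aryl bonds C4–C5 and C25–C17 and the ether bonds C4–O3 and C25–O26 are cut. This leaves diol 12 and the two-carbon unit C4–C25, supplied as the bis(dimethyl acetal) 13. Each aryl bond is ortho to an oxygen substituent and closes a six-membered ring from a 2-arylethanol, which is the oxa-Pictet–Spengler retron. The C4–C25 bond is already present in 13, so the cage closes on stable arenes and C4/C25 need no external control.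

**12 from 11 from 10.** The carbinol centres C2 and C27 come from the diketone 11 by reagent-controlled reduction, and 11 from the diene 10 by Markovnikov oxidation of both vinyl groups. The two-carbon arms thus go back to the vinyl groups that an SN2′ reaction leaves behind.

**10 from 5 and 8.** The C6–C14 and C16–C15 bonds are cut, each with allylic transposition. This gives two equivalents of the aryl Grignard reagent 8 and the dienyl bis-phosphate 5, whose central single bond is C14–C15. This is the key disconnection: it creates the only two stereocentres that cannot be derived from others, from achiral partners and under catalyst control, and it forms both in one flask. The forward reaction must favour γ-attack twice and choose the same enantioface sense twice.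

**5 from 1; 8 from 6.** 5 comes from the diol 3 with chlorophosphate 4, and 3 from muconic acid 1 through its dimethyl ester 2. 8 comes from bromide 7, which is the benzyl ether of phenol 6.

## Alternatives that were turned down

**Alternative 1:** The disconnection is at the C7–O and C12–O bonds (and C23–O, C18–O). The key step would be a [4+2] addition of singlet oxygen across C7/C12 of each benzene oxide ring of a cage bis(arene oxide) A2, anti to the oxirane, giving the bis(epoxy endoperoxide) A1.
- For it: one reagent installs both remaining oxygens of each ring and sets the C12 oxygen trans to the oxirane by a purely steric rule. On this point it is stronger than the chosen route, which needs a directed hydride delivery in step 13.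
- Against it: A2 carries two benzene oxides, which equilibrate with oxepines and aromatise to phenols with traces of acid, on a cage with benzylic ether bonds. The oxirane face on A2 is the same unsolved remote-face problem, now on an arene. The endoperoxide of A1 must then be opened to ketone at C7 and alcohol at C12, yet the two bridgehead C–H bonds are equivalent in reactivity, so the C7/C12 problem returns. The strategy also says nothing about how the cage is made.
- Comparison: the chosen strategy gives up the oxidation economy, and offers in its place stable aromatic intermediates up to 17, a built-in answer to C7 versus C12 (benzyl versus methyl), and a defined route to the cage.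

**Alternative 2:** The disconnection is at C2–C14 and C27–C15. The key step would be an electroreductive dicarboxylation (Mg anode, CO2) of the stilbene-type C14=C15 alkene of the acetonide-protected dibenzocyclooctatriene trans-diol A4, giving the trans-diacid A3 after epimerisation.
- For it: the eight-membered carbocycle exists from the start, so no strained cage has to be closed late by a Friedel–Crafts reaction, and no Cope-labile diene is handled. On these two points it is stronger than the chosen route.
- Against it: the C14=C15 alkene of A4 is twisted out of conjugation in the eight-membered ring and flanked by ortho-methoxy groups, which works against the radical-anion carboxylation. The relation between the C4/C25 diol and the C14/C15 diacid is left to an equilibration. Each CO2H must then be turned into a CH(CH3)–O unit with a new stereocentre (C2, C27) and joined to the C4/C25 oxygens, which costs roughly eight further steps with no obvious control element. Absolute configuration needs a separate asymmetric step. The symmetrical dimethoxyarenes of A3 also leave C7 and C12 undifferentiated.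
- Comparison: the chosen strategy sets C14/C15 absolutely by catalysis, has the C2/C27 carbons in place as vinyl groups straight after the key step, and reaches the cage in three further steps.

**Alternative 3:** The disconnection is at the four oxirane C–O bonds. The key step would be a twofold Weitz–Scheffer epoxidation (tBuOOH, chiral quaternary ammonium phase-transfer catalyst) of the bis(quinone monoketal) A6 at C9=C11 and C20=C22, giving the bis(epoxy enone ketal) A5.
- For it: it meets the hardest remote stereochemical problem with reagent control, the monoketal fixes the regiochemistry, and the twofold symmetry means one catalyst serves both rings. On the oxirane question it is exactly as strong as the chosen route, because A6 and A5 are the same compounds as 18 and 19 and the same reaction is step 12.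
- Against it: as a strategy it forms no C–C bond and no ring, and it presupposes A6 without saying how a cage with six carbon stereocentres is obtained, which is the larger part of the problem.
- Comparison: the two are not exclusive. The chosen strategy supplies the route to A6 that alternative 3 leaves open and uses its epoxidation as a downstream step.

Key step: step 6

## Remarks before the steps

- Remark 1: 3-bromo-4-methoxyphenol (6) is taken to be a commercial compound.
- Remark 2: in step 6 the ligand enantiomer that gives (3S,4S)-10 is chosen by trial. In step 12 the named enantiomer of the catalyst is assumed to give the configuration shown; if the sense proves opposite, its antipode is used (for the cinchonidinium salt, the cinchoninium pseudo-enantiomer).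

## Route

Step 1
Reactants: 1 trans,trans-muconic acid
Product: 2 dimethyl (2E,4E)-hexa-2,4-dienedioate
Conditions: MeOH, H2SO4 (cat.), reflux
Reagents that add atoms: methanol, CO
Why: Fischer esterification; acid leaves the (E,E)-diene untouched, and the diester, unlike the diacid, is soluble enough for a low-temperature hydride reduction.

Step 2
Reactants: 2 dimethyl (2E,4E)-hexa-2,4-dienedioate
Product: 3 (2E,4E)-hexa-2,4-diene-1,6-diol
Conditions: iBu2AlH (4.4 equiv), CH2Cl2/toluene, −78 → 0 °C; aq. potassium sodium tartrate
Reagents that add atoms: none
Why: 1,2-reduction of a conjugated ester to the allylic alcohol by an aluminium hydride; at low temperature conjugate reduction does not compete, so both E-alkenes are kept.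

Step 3
Reactants: 3 (2E,4E)-hexa-2,4-diene-1,6-diol; 4 diethyl chlorophosphate
Product: 5 tetraethyl (2E,4E)-hexa-2,4-diene-1,6-diyl bis(phosphate)
Conditions: ClP(O)(OEt)2 (2.4 equiv), pyridine, DMAP (cat.), CH2Cl2, 0 °C
Reagents that add atoms: diethyl chlorophosphate 4, CCOP(=O)(Cl)OCC
Why: O-phosphorylation of primary allylic alcohols; the diethyl phosphate is the leaving group that copper-catalysed allylic substitution handles well, and the product is used soon after a short filtration because dienyl phosphates ionise easily.

Step 4
Reactants: 6 3-bromo-4-methoxyphenol
Product: 7 4-(benzyloxy)-2-bromo-1-methoxybenzene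
Conditions: BnBr, K2CO3, DMF, rt
Reagents that add atoms: benzyl bromide, BrCc1ccccc1
Why: Williamson ether synthesis on the phenol; the benzyl group marks the oxygen that ends as the C12/C18 carbinol and can be removed alone, while the methyl ether ends as the C7/C23 ketal and ketone.

Step 5
Reactants: 7 4-(benzyloxy)-2-bromo-1-methoxybenzene
Product: 8 [5-(benzyloxy)-2-methoxyphenyl]magnesium bromide (THF solution, titrated)
Conditions: Mg turnings, I2 (cat.), THF, 40 °C → rt
Reagents that add atoms: magnesium, [Mg]
Why: Grignard formation by magnesium insertion into the aryl bromide; both ether groups are inert and the ortho-methoxy group stabilises the reagent.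

Step 6
Reactants: 5 tetraethyl (2E,4E)-hexa-2,4-diene-1,6-diyl bis(phosphate); 8 [5-(benzyloxy)-2-methoxyphenyl]magnesium bromide (2.6 equiv)
Product: 10 (3S,4S)-3,4-bis[5-(benzyloxy)-2-methoxyphenyl]hexa-1,5-diene, via mono-arylated dienyl phosphate 9 (not isolated)
Conditions: CuBr·SMe2 (5 mol %), the appropriate enantiomer of binaphthyl-2,2′-diyl N,N-bis(1-phenylethyl)phosphoramidite (11 mol %; axis and both centres of like configuration), CH2Cl2, −78 °C, 8 added over 3 h; quench at −78 °C; work-up and chromatography below 20 °C, stored at −20 °C
Reagents that add atoms: [5-(benzyloxy)-2-methoxyphenyl]magnesium bromide 8, COc1ccc(OCc2ccccc2)cc1[Mg]Br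
Why: The Grignard reagent transfers its aryl group to the monovalent copper–phosphoramidite complex; the aryl cuprate binds the C2=C3 alkene of 5 anti to the phosphate, adds oxidatively at the γ carbon to a σ-allyl trivalent copper species and eliminates reductively, which forms C6–C14 and leaves a vinyl group (9); 9 is again a primary (E)-allylic phosphate and reacts in the same way at C15, forming C16–C15. The closest known reaction type is the copper-catalysed enantioselective anti-SN2′ substitution of primary allylic phosphates and halides with Grignard reagents, aryl ones included; its twofold use on a conjugated dienyl bis-phosphate is an extension of that chemistry. No ring is closed. C14 is set by the enantioface choice of the chiral ligand on copper in the first event, and C15 by the same catalyst in the second event, where it has to override the bias of the neighbouring new stereocentre; both should come out S. The step needs γ-attack in preference to α-attack and to ε-attack through the diene; fast reductive elimination from the γ-bound copper species, which phosphoramidite ligands, CH2Cl2, low temperature and a low standing concentration of Grignard reagent favour, should secure it. Errors of the catalyst end mostly in the meso diastereomer, which chromatography removes, so the twofold-symmetric product should be of higher enantiopurity than a single event would give. The product must stay cold because 3,4-diaryl-1,5-dienes undergo Cope rearrangement to the conjugated 1,6-diaryl isomer on warming.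

Step 7
Reactants: 10 (3S,4S)-3,4-bis[5-(benzyloxy)-2-methoxyphenyl]hexa-1,5-diene
Product: 11 (3S,4S)-3,4-bis[5-(benzyloxy)-2-methoxyphenyl]hexane-2,5-dione
Conditions: PdCl2 (10 mol %), CuCl (1 equiv, reoxidised by O2), O2 (1 atm), DMF/H2O 7:1, rt
Reagents that add atoms: water, O
Why: Tsuji–Wacker oxidation; Markovnikov hydroxypalladation of each terminal vinyl group gives the methyl ketone, and the reaction is run at room temperature and stopped early so that the benzylic α-centres do not enolise. A 1,5-diene without substituents at its internal alkene carbons is not prone to the Cope rearrangement catalysed by divalent palladium.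

Step 8
Reactants: 11 (3S,4S)-3,4-bis[5-(benzyloxy)-2-methoxyphenyl]hexane-2,5-dione
Product: 12 (2R,3S,4S,5R)-3,4-bis[5-(benzyloxy)-2-methoxyphenyl]hexane-2,5-diol
Conditions: (S)-2-methyl-CBS-oxazaborolidine (40 mol %), BH3·SMe2 (1.5 equiv), THF, −20 °C; MeOH
Reagents that add atoms: none
Why: Corey–Bakshi–Shibata reduction; the (S)-catalyst distinguishes methyl from the branched α-carbon and gives the (R)-carbinol at both C2 and C27. The Felkin–Anh preference of the substrate, with the aryl group anti to the incoming hydride, leads to the same 2,3-syn relation, so reagent and substrate are matched.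

Step 9
Reactants: 12 (2R,3S,4S,5R)-3,4-bis[5-(benzyloxy)-2-methoxyphenyl]hexane-2,5-diol; 13 1,1,2,2-tetramethoxyethane (1.05 equiv)
Product: 16 cage bis(benzyl ether): two 8-benzyloxy-5-methoxy-3-methylisochroman units joined C1–C1′ (C4–C25) and C4–C4′ (C14–C15) with 2R,4S,14S,15S,25S,27R configuration, via mono-closed isochroman acetal 14 (not isolated), via bridged methyl acetal 15 (not isolated)
Conditions: TMSOTf (0.2 equiv), 5 Å molecular sieves, CH2Cl2 (0.01 M), −40 → 0 °C
Reagents that add atoms: 1,1,2,2-tetramethoxyethane 13, COC(OC)C(OC)OC
Why: Oxa-Pictet–Spengler reaction run twice on one two-carbon dielectrophile: acetal exchange at O3 and loss of methanol give an oxocarbenium ion at C4 that is attacked by C5, the free position ortho to the benzyloxy group (six-membered closure, then loss of a proton), giving 14; O26 then takes up the remaining acetal (15) and the C25 oxocarbenium ion, an analogue of a 2-alkoxy glycosyl cation, is attacked by C17 in the same way. C4 and C25 are set by the cage: the peri methoxy group at C7 holds the C14 substituent axial so that the C4 substituent enters cis to it, only this epimer can reach O26, and a wrong C4 epimer can revert through ionisation of the benzylic C4–O3 bond. High dilution and one equivalent of 13 keep the reaction intramolecular.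

Step 10
Reactants: 16 cage bis(benzyl ether)
Product: 17 cage bis-phenol (free hydroxyl at C12 and C18, methyl ether at C7 and C23)
Conditions: H2 (1 atm), Pd/C (10% palladium on carbon), EtOAc, rt, stopped at full conversion
Reagents that add atoms: none
Why: Hydrogenolysis of aryl benzyl ethers, which is much faster than cleavage of the cyclic benzylic ether bonds C4–O3 and C25–O26; no alkene is present at this stage.

Step 11
Reactants: 17 cage bis-phenol
Product: 18 cage bis(quinone monoketal) (ketone at C12 and C18, dimethyl ketal at C7 and C23)
Conditions: PhI(OAc)2 (2.2 equiv), MeOH, 0 °C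
Reagents that add atoms: methanol, CO
Why: Oxidative dearomatisation of a 4-methoxyphenol by a trivalent iodine reagent in methanol; the phenoxenium ion is trapped para to the hydroxyl, so the carbonyl appears at the former phenol carbon and the ketal at the former anisole carbon.

Step 12
Reactants: 18 cage bis(quinone monoketal)
Product: 19 cage bis(epoxy enone ketal), both oxiranes on the α face (9R,11S,20S,22R by the CIP rules for this compound)
Conditions: tBuOOH (3 equiv), N-benzylcinchonidinium chloride (20 mol %), aq. NaOH (cat.), toluene, 0 °C
Reagents that add atoms: tert-butyl hydroperoxide, CC(C)(C)OO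
Why: Weitz–Scheffer nucleophilic epoxidation under chiral phase-transfer catalysis; the peroxide anion adds to C9 (C22), the β-carbon of the only disubstituted enone alkene, and the enolate closes the oxirane with loss of tert-butoxide. The chiral ammonium ion pair chooses the α face, because the substrate itself offers almost no bias at this remote alkene; the tetrasubstituted C5=C6 and C16=C17 alkenes do not react.

Step 13
Reactants: 19 cage bis(epoxy enone ketal)
Product: 20 cage bis(epoxy alcohol ketal) (12S,18S; hydroxyls on the β face, trans to the oxiranes)
Conditions: iBu2AlH (3 equiv), THF, −78 °C; aq. potassium sodium tartrate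
Reagents that add atoms: none
Why: 1,2-reduction of the enone carbonyl with hydride delivered from aluminium bound to the neighbouring oxirane oxygen, that is on the α face, which places the hydroxyl trans to the oxirane; the ketals at C7 and C23 are inert, so no choice between carbonyl groups arises.

Step 14
Reactants: 20 cage bis(epoxy alcohol ketal)
Product: 21 epoxytwinol A
Conditions: oxalic acid, THF/H2O, rt
Reagents that add atoms: water, O
Why: Acid hydrolysis of the two dimethyl ketals to the C7 and C23 ketones under conditions mild enough for the oxiranes and the allylic alcohols; no stereocentre is touched.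

## Compound list

1 | trans,trans-muconic acid | OC(=O)/C=C/C=C/C(=O)O | starting material
2 | dimethyl (2E,4E)-hexa-2,4-dienedioate | COC(=O)/C=C/C=C/C(=O)OC | intermediate
3 | (2E,4E)-hexa-2,4-diene-1,6-diol | OC/C=C/C=C/CO | intermediate
4 | diethyl chlorophosphate | CCOP(=O)(Cl)OCC | starting material
5 | tetraethyl (2E,4E)-hexa-2,4-diene-1,6-diyl bis(phosphate) | CCOP(=O)(OCC)OC/C=C/C=C/COP(=O)(OCC)OCC | intermediate
6 | 3-bromo-4-methoxyphenol | COc1ccc(O)cc1Br | starting material
7 | 4-(benzyloxy)-2-bromo-1-methoxybenzene | COc1ccc(OCc2ccccc2)cc1Br | intermediate
8 | [5-(benzyloxy)-2-methoxyphenyl]magnesium bromide | COc1ccc(OCc2ccccc2)cc1[Mg]Br | intermediate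
9 | diethyl (2E,4S)-4-[5-(benzyloxy)-2-methoxyphenyl]hexa-2,5-dien-1-yl phosphate | C=C[C@H](c1cc(OCc2ccccc2)ccc1OC)/C=C/COP(=O)(OCC)OCC | intermediate (not isolated)
10 | (3S,4S)-3,4-bis[5-(benzyloxy)-2-methoxyphenyl]hexa-1,5-diene | C=C[C@H](c1cc(OCc2ccccc2)ccc1OC)[C@@H](c1cc(OCc2ccccc2)ccc1OC)C=C | intermediate
11 | (3S,4S)-3,4-bis[5-(benzyloxy)-2-methoxyphenyl]hexane-2,5-dione | CC(=O)[C@H](c1cc(OCc2ccccc2)ccc1OC)[C@@H](c1cc(OCc2ccccc2)ccc1OC)C(C)=O | intermediate
12 | (2R,3S,4S,5R)-3,4-bis[5-(benzyloxy)-2-methoxyphenyl]hexane-2,5-diol | C[C@@H](O)[C@H](c1cc(OCc2ccccc2)ccc1OC)[C@@H](c1cc(OCc2ccccc2)ccc1OC)[C@@H](C)O | intermediate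
13 | 1,1,2,2-tetramethoxyethane | COC(OC)C(OC)OC | starting material
14 | mono-closed isochroman: 8-benzyloxy-1-(dimethoxymethyl)-5-methoxy-3-methylisochroman carrying at C14 the 1-aryl-2-hydroxypropyl chain, dimethoxymethyl group cis to that chain | C[C@H]1O[C@H](C(OC)OC)c2c(c(OC)ccc2OCc2ccccc2)[C@@H]1[C@@H](c1cc(OCc2ccccc2)ccc1OC)[C@@H](C)O | intermediate (not isolated)
15 | bridged methyl acetal: as 14 with O26 bonded to C25, one methoxy group left on C25 | C[C@H]1O[C@H]2c3c(c(OC)ccc3OCc3ccccc3)[C@@H]1[C@@H](c1cc(OCc3ccccc3)ccc1OC)[C@@H](C)OC2OC | intermediate (not isolated)
16 | cage bis(benzyl ether) (benzyloxy at C12 and C18, methoxy at C7 and C23; 2R,4S,14S,15S,25S,27R) | C[C@H]1O[C@H]2c3c(c(OC)ccc3OCc3ccccc3)[C@@H]1[C@H]1c3c(c(OCc4ccccc4)ccc3OC)[C@@H]2O[C@@H]1C | intermediate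
17 | cage bis-phenol (hydroxyl at C12 and C18, methoxy at C7 and C23) | C[C@H]1O[C@H]2c3c(c(OC)ccc3O)[C@@H]1[C@H]1c3c(c(O)ccc3OC)[C@@H]2O[C@@H]1C | intermediate
18 | cage bis(quinone monoketal) (ketone at C12 and C18, dimethyl ketal at C7 and C23) | C[C@H]1O[C@H]2C3=C(C(OC)(OC)C=CC3=O)[C@@H]1[C@H]1C3=C(C(=O)C=CC3(OC)OC)[C@@H]2O[C@@H]1C | intermediate
19 | cage bis(epoxy enone ketal), oxiranes on the α face | C[C@H]1O[C@H]2C3=C(C(OC)(OC)[C@@H]4O[C@@H]4C3=O)[C@@H]1[C@H]1C3=C(C(=O)[C@H]4O[C@H]4C3(OC)OC)[C@@H]2O[C@@H]1C | intermediate
20 | cage bis(epoxy alcohol ketal), hydroxyls β and trans to the oxiranes | C[C@H]1O[C@H]2C3=C(C(OC)(OC)[C@@H]4O[C@@H]4[C@H]3O)[C@@H]1[C@H]1C3=C([C@H](O)[C@H]4O[C@H]4C3(OC)OC)[C@@H]2O[C@@H]1C | intermediate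
21 | epoxytwinol A | C[C@H]1O[C@H]2C3=C(C(=O)[C@@H]4O[C@@H]4[C@H]3O)[C@@H]1[C@H]1C3=C([C@H](O)[C@H]4O[C@H]4C3=O)[C@@H]2O[C@@H]1C | target

## Step count and risks

Total: 14 steps. Longest linear sequence: 12 steps (1, 2, 3, 6 to 14); the aryl branch (4, 5) joins at step 6.

**Step 6 (key step).** The second substitution is the likeliest point of failure: attack shifts to the α- or ε-carbon because the γ-carbon of 9 is flanked by a new stereocentre, the catalyst loses control against that centre so that the meso diene grows, and the product rearranges sigmatropically if it warms. The ortho-methoxy aryl Grignard reagent may also transfer more slowly than simple aryl reagents. The fallback forms C14–C15 by enolate coupling and sets out from bromide 7. Pd-catalysed α-arylation of tert-butyl acetate (Pd2(dba)3, P(tBu)3, LiN(SiMe3)2) would give tert-butyl [5-(benzyloxy)-2-methoxyphenyl]acetate F1, and CF3CO2H would free [5-(benzyloxy)-2-methoxyphenyl]acetic acid F2. Acylation of (S)-4-benzyloxazolidin-2-one through the pivaloyl mixed anhydride would give the imide (S)-4-benzyl-3-{[5-(benzyloxy)-2-methoxyphenyl]acetyl}oxazolidin-2-one F3. Oxidative homocoupling of its titanium enolate (TiCl4, Et3N) would join the two α-carbons under auxiliary control to the (2S,3S)-2,3-diarylsuccinoyl bis-imide F4. Transamidation (MeNH(OMe)·HCl, AlMe3) would give the bis(Weinreb amide) F5, and MeMgBr would convert it into diketone 11, where the route is rejoined. This path avoids the diene altogether.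

**Step 9.** The second ring closure may fail on strain, the first closure may give the C4 epimer that cannot bridge and then fail to equilibrate, or acetal exchange may run between molecules and give oligomers. The fallback separates the two closures and sets out from diol 12. One oxa-Pictet–Spengler reaction with one equivalent of methyl 2,2-dimethoxyacetate (BF3·OEt2) would give the methyl isochroman-1-carboxylate F6 with the C27 hydroxyl free, and NaOMe can equilibrate its C4 epimers through the ester enolate. iBu2AlH at −78 °C would reduce the ester to the aldehyde, which the C27 hydroxyl holds as the bridged lactol F7. TMSOTf would then ionise the lactol and close the second ring to 16.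

**Step 12.** Facial selectivity may be poor: the chiral ion pair has to distinguish two faces of a hindered substrate that differ only far from the alkene, and α/β mixtures on two rings multiply. The fallback replaces reagent control by an auxiliary in the ketal and sets out from 18. Ketal exchange with (2S,4S)-pentane-2,4-diol (pyridinium p-toluenesulfonate, benzene) would give the bis(1,3-dioxane) quinone monoketal F8, whose axial methyl group shields one face of the adjacent alkene; the antipodal diol is used if it shields the wrong one. Epoxidation with H2O2/LiOH would give the bis-epoxide F9, iBu2AlH the bis(epoxy alcohol) F10, and aqueous acid would remove the auxiliary to give 21.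

**Step 13.** Hydride may add anti to the oxirane, the sterically and electronically normal course, if the aluminium reagent does not bind the oxirane oxygen; this would give the cis epoxy alcohol. The fallback accepts that outcome and inverts, setting out from 19. NaBH4/CeCl3 in MeOH would give the bis(cis-epoxy alcohol) F11. A Mitsunobu reaction (4-nitrobenzoic acid, PPh3, diisopropyl azodicarboxylate) would invert C12 and C18 to the bis(4-nitrobenzoate) F12, and K2CO3/MeOH would give 20.

**Step 7.** Palladium hydride species may move the alkene into conjugation with the arene and erase C14/C15, the acidic medium may epimerise the α-aryl ketone, or the 1,4-diketone may cyclise to a furan. The fallback avoids palladium and acid and sets out from 10. A Mukaiyama hydration (Co(acac)2, PhSiH3, O2, iPrOH) would give the diol F13 as a mixture at the carbinol centres, and buffered Dess–Martin periodinane would oxidise it to 11.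

## Further compounds

F1 | step 6 | tert-butyl [5-(benzyloxy)-2-methoxyphenyl]acetate | COc1ccc(OCc2ccccc2)cc1CC(=O)OC(C)(C)C
F2 | step 6 | [5-(benzyloxy)-2-methoxyphenyl]acetic acid | COc1ccc(OCc2ccccc2)cc1CC(=O)O
F3 | step 6 | (S)-4-benzyl-3-{[5-(benzyloxy)-2-methoxyphenyl]acetyl}oxazolidin-2-one | COc1ccc(OCc2ccccc2)cc1CC(=O)N1[C@@H](Cc2ccccc2)COC1=O
F4 | step 6 | (2S,3S)-2,3-bis[5-(benzyloxy)-2-methoxyphenyl]succinoyl bis[(S)-4-benzyloxazolidin-2-one] | O=C(N1[C@@H](Cc2ccccc2)COC1=O)[C@H](c1cc(OCc2ccccc2)ccc1OC)[C@@H](c1cc(OCc2ccccc2)ccc1OC)C(=O)N1[C@@H](Cc2ccccc2)COC1=O
F5 | step 6 | (2S,3S)-2,3-bis[5-(benzyloxy)-2-methoxyphenyl]-N1,N4-dimethoxy-N1,N4-dimethylsuccinamide | CON(C)C(=O)[C@H](c1cc(OCc2ccccc2)ccc1OC)[C@@H](c1cc(OCc2ccccc2)ccc1OC)C(=O)N(C)OC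
F6 | step 9 | methyl 8-benzyloxy-5-methoxy-3-methylisochroman-1-carboxylate carrying the 1-aryl-2-hydroxypropyl chain at C14, ester cis to that chain | C[C@H]1O[C@H](C(=O)OC)c2c(c(OC)ccc2OCc2ccccc2)[C@@H]1[C@@H](c1cc(OCc2ccccc2)ccc1OC)[C@@H](C)O
F7 | step 9 | bridged lactol (15 with hydroxyl in place of the C25 methoxy group) | C[C@H]1O[C@H]2c3c(c(OC)ccc3OCc3ccccc3)[C@@H]1[C@@H](c1cc(OCc3ccccc3)ccc1OC)[C@@H](C)OC2O
F8 | step 12 | cage bis(quinone monoketal) as its bis[(4S,6S)-4,6-dimethyl-1,3-dioxane] ketal | C[C@H]1O[C@H]2C3=C(C5(O[C@@H](C)C[C@H](C)O5)C=CC3=O)[C@@H]1[C@H]1C3=C(C(=O)C=CC35O[C@@H](C)C[C@H](C)O5)[C@@H]2O[C@@H]1C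
F9 | step 12 | bis(α-epoxide) of F8 | C[C@H]1O[C@H]2C3=C(C5(O[C@@H](C)C[C@H](C)O5)[C@@H]4O[C@@H]4C3=O)[C@@H]1[C@H]1C3=C(C(=O)[C@H]4O[C@H]4C35O[C@@H](C)C[C@H](C)O5)[C@@H]2O[C@@H]1C
F10 | step 12 | bis(epoxy alcohol) from F9, hydroxyls trans to the oxiranes | C[C@H]1O[C@H]2C3=C(C5(O[C@@H](C)C[C@H](C)O5)[C@@H]4O[C@@H]4[C@H]3O)[C@@H]1[C@H]1C3=C([C@H](O)[C@H]4O[C@H]4C35O[C@@H](C)C[C@H](C)O5)[C@@H]2O[C@@H]1C
F11 | step 13 | C12,C18-bis-epimer of 20 (hydroxyls cis to the oxiranes) | C[C@H]1O[C@H]2C3=C(C(OC)(OC)[C@@H]4O[C@@H]4[C@@H]3O)[C@@H]1[C@H]1C3=C([C@@H](O)[C@H]4O[C@H]4C3(OC)OC)[C@@H]2O[C@@H]1C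
F12 | step 13 | bis(4-nitrobenzoate) of 20 | C[C@H]1O[C@H]2C3=C(C(OC)(OC)[C@@H]4O[C@@H]4[C@H]3OC(=O)c3ccc(cc3)[N+](=O)[O-])[C@@H]1[C@H]1C3=C([C@H](OC(=O)c4ccc(cc4)[N+](=O)[O-])[C@H]4O[C@H]4C3(OC)OC)[C@@H]2O[C@@H]1C
F13 | step 7 | (3S,4S)-3,4-bis[5-(benzyloxy)-2-methoxyphenyl]hexane-2,5-diol, mixture at C2 and C5 | CC(O)[C@H](c1cc(OCc2ccccc2)ccc1OC)[C@@H](c1cc(OCc2ccccc2)ccc1OC)C(C)O
A1 | alternative 1 | cage bis(epoxy endoperoxide) | C[C@H]1O[C@H]2C3=C([C@H]5OO[C@@H]3[C@H]4O[C@@H]54)[C@@H]1[C@H]1C3=C([C@@H]5OO[C@H]3[C@@H]4O[C@H]54)[C@@H]2O[C@@H]1C
A2 | alternative 1 | cage bis(arene oxide) | C[C@H]1O[C@H]2C=3C(=C[C@@H]4O[C@@H]4C=3)[C@@H]1[C@H]1C=3C(=C[C@H]4O[C@H]4C=3)[C@@H]2O[C@@H]1C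
A3 | alternative 2 | acetonide-protected trans-11,12-dicarboxylic acid of the tetramethoxydibenzocyclooctadiene trans-diol | CC1(C)O[C@H]2c3c(OC)ccc(OC)c3[C@@H](C(=O)O)[C@H](C(=O)O)c3c(OC)ccc(OC)c3[C@@H]2O1
A4 | alternative 2 | acetonide-protected tetramethoxydibenzocyclooctatriene trans-diol | CC1(C)O[C@H]2c3c(OC)ccc(OC)c3C=Cc3c(OC)ccc(OC)c3[C@@H]2O1
A5 | alternative 3 | cage bis(epoxy enone ketal), identical with 19 | C[C@H]1O[C@H]2C3=C(C(OC)(OC)[C@@H]4O[C@@H]4C3=O)[C@@H]1[C@H]1C3=C(C(=O)[C@H]4O[C@H]4C3(OC)OC)[C@@H]2O[C@@H]1C
A6 | alternative 3 | cage bis(quinone monoketal), identical with 18 | C[C@H]1O[C@H]2C3=C(C(OC)(OC)C=CC3=O)[C@@H]1[C@H]1C3=C(C(=O)C=CC3(OC)OC)[C@@H]2O[C@@H]1C
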